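The carbocycle of the tetrahydrobenzofuranone (C3a, C4, C5, C6, C7, C7a; benzofuran numbering) is closed last by a Diels–Alder reaction that makes C5–C6 and C7–C7a together. It exploits the masked 1,3-dicarbonyl C4–C3a–C7a: an α-acetyl-γ-butyrolactone (ring O1, C2, C3, C3a, C7a), assembled from the L-glutamic-acid-derived lactone acid, Meldrum's acid and geranyl bromide, is silylated to a cyclic 1,1,3-trioxygenated diene. Vinylboronic acid pinacol ester delivers C6–C7 as a hydroxyethylene equivalent; C–B oxidation and loss of silanol then reveal the 7-hydroxy vinylogous ester and the free acid in the same flask.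

Key step: step 9

Remark: atoms are labelled as in the target (O1, C2, C3, C3a, C4 to C7, C7a; C1' is the side-chain carbinol carbon), and compounds 1, 2, 5 and 14 are taken as commercial.

Step 1
Reactants: 1 (2S)-5-oxotetrahydrofuran-2-carboxylic acid; 2 Meldrum's acid
Product: 4 allyl 3-oxo-3-[(2S)-5-oxotetrahydrofuran-2-yl]propanoate, via acyl Meldrum's acid 3 (not isolated)
Conditions: DCC, DMAP, CH2Cl2, 0 °C to rt; filter; then allyl alcohol, toluene, 90 °C
Reagents that add atoms: allyl alcohol, C=CCO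
Why: Carbodiimide-mediated C-acylation of Meldrum's acid followed by thermal alcoholysis of the acyl Meldrum's acid (loss of acetone and CO2) is a standard β-keto ester synthesis that should leave the lactone and its stereocenter (future C2) untouched.

Step 2
Reactants: 4 allyl 3-oxo-3-[(2S)-5-oxotetrahydrofuran-2-yl]propanoate; 5 geranyl bromide
Product: 6 allyl (4E)-5,9-dimethyl-2-[(2S)-5-oxotetrahydrofuran-2-carbonyl]deca-4,8-dienoate (both C2 epimers)
Conditions: K2CO3, acetone, rt
Reagents that add atoms: none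
Why: SN2 C-alkylation of the doubly activated methylene by the primary allylic bromide needs only carbonate, which should not enolise the lactone stereocenter; the new α-stereocenter is removed in step 3.

Step 3
Reactants: 6 allyl (4E)-5,9-dimethyl-2-[(2S)-5-oxotetrahydrofuran-2-carbonyl]deca-4,8-dienoate
Product: 7 (5S)-5-[(4E)-5,9-dimethyldeca-4,8-dienoyl]dihydrofuran-2(3H)-one
Conditions: Pd(PPh3)4 (cat.), morpholine, THF, rt
Reagents that add atoms: none
Why: Tsuji–Trost deallylation with decarboxylation: zerovalent palladium ionises the allyl ester, morpholine traps the allyl group and the β-keto acid loses CO2 under neutral conditions, which should preserve the α-acyloxy ketone stereocenter.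

Step 4
Reactants: 7 (5S)-5-[(4E)-5,9-dimethyldeca-4,8-dienoyl]dihydrofuran-2(3H)-one
Product: 8 (5S)-5-[(2S,5E)-2-hydroxy-6,10-dimethylundeca-5,9-dien-2-yl]dihydrofuran-2(3H)-one
Conditions: MeTi(O-i-Pr)3, THF, −20 °C to rt; aq. NH4Cl
Reagents that add atoms: methyltitanium triisopropoxide, C[Ti](OC(C)C)(OC(C)C)OC(C)C
Why: The non-chelating, ketone-selective organotitanium reagent should add under polar Felkin–Anh control (methyl anti to the ring oxygen and past the hydrogen of C2), which sets C1' as (S) while the lactone and alkenes stay inert.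

Step 5
Reactants: 8 (5S)-5-[(2S,5E)-2-hydroxy-6,10-dimethylundeca-5,9-dien-2-yl]dihydrofuran-2(3H)-one
Product: 9 (5S)-5-[(2S,5E,9E)-2,11-dihydroxy-6,10-dimethylundeca-5,9-dien-2-yl]dihydrofuran-2(3H)-one
Conditions: SeO2 (cat.), t-BuOOH, salicylic acid (cat.), CH2Cl2, rt
Reagents that add atoms: tert-butyl hydroperoxide, CC(C)(C)OO
Why: Riley allylic oxidation (ene reaction with SeO2, then [2,3]-sigmatropic shift) is selective for the (E)-methyl group of a terminal isopropylidene unit and should give the (E)-allylic alcohol.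

Step 6
Reactants: 9 (5S)-5-[(2S,5E,9E)-2,11-dihydroxy-6,10-dimethylundeca-5,9-dien-2-yl]dihydrofuran-2(3H)-one
Product: 11 (2E,6E,10S)-10-hydroxy-2,6,10-trimethyl-10-[(2S)-5-oxotetrahydrofuran-2-yl]deca-2,6-dienoic acid, via enal 10 (not isolated)
Conditions: TEMPO (cat.), PhI(OAc)2, CH2Cl2, rt; then NaClO2, NaH2PO4, 2-methyl-2-butene, t-BuOH–H2O, 0 °C to rt
Reagents that add atoms: sodium chlorite, [Na+].[O-]Cl=O
Why: Oxoammonium oxidation of the primary allylic alcohol to the enal and Pinnick oxidation to the acid should spare the tertiary alcohol, the lactone and the alkene geometry.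

Step 7
Reactants: 11 (2E,6E,10S)-10-hydroxy-2,6,10-trimethyl-10-[(2S)-5-oxotetrahydrofuran-2-yl]deca-2,6-dienoic acid
Product: 12 (2E,6E,10S)-10-[(2S,4RS)-4-acetyl-5-oxotetrahydrofuran-2-yl]-10-hydroxy-2,6,10-trimethyldeca-2,6-dienoic acid
Conditions: LiN(i-Pr)2 (3.3 equiv), THF, −78 °C; N-methoxy-N-methylacetamide, −78 to 0 °C; 1 M HCl
Reagents that add atoms: N-methoxy-N-methylacetamide, CC(=O)N(C)OC
Why: After deprotonation of the acid and the tertiary alcohol, the third equivalent of base forms the lactone enolate, which is C-acylated by the N-methoxy-N-methylamide (crossed Claisen condensation through a stable tetrahedral chelate); the new stereocenter at C3a is lost in step 8.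

Step 8
Reactants: 12 (2E,6E,10S)-10-[(2S,4RS)-4-acetyl-5-oxotetrahydrofuran-2-yl]-10-hydroxy-2,6,10-trimethyldeca-2,6-dienoic acid
Product: 13 trimethylsilyl (2E,6E,10S)-2,6,10-trimethyl-10-(trimethylsilyloxy)-10-[(2S)-5-(trimethylsilyloxy)-4-[1-(trimethylsilyloxy)ethenyl]-2,3-dihydrofuran-2-yl]deca-2,6-dienoate
Conditions: Me3SiOTf (5 equiv), Et3N (6 equiv), Et2O, 0 °C to rt; pentane extraction under argon, used crude
Reagents that add atoms: trimethylsilyl trifluoromethanesulfonate, C[Si](C)(C)OS(=O)(=O)C(F)(F)F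
Why: Soft enolisation (silyl triflate and amine) of the β-keto lactone should give the cyclic 1,3-bis(silyloxy)diene, while the acid and the tertiary alcohol are silylated in the same operation.

Step 9
Reactants: 13 trimethylsilyl (2E,6E,10S)-2,6,10-trimethyl-10-(trimethylsilyloxy)-10-[(2S)-5-(trimethylsilyloxy)-4-[1-(trimethylsilyloxy)ethenyl]-2,3-dihydrofuran-2-yl]deca-2,6-dienoate; 14 vinylboronic acid pinacol ester
Product: 17 (2E,6E,10S)-10-hydroxy-10-[(2S,7R)-7-hydroxy-4-oxo-2,3,4,5,6,7-hexahydro-1-benzofuran-2-yl]-2,6,10-trimethyldeca-2,6-dienoic acid (the target), via boronate cycloadduct 15 (not isolated), via borate ester 16 (not isolated)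
Conditions: 14 (excess), toluene, 90 °C, sealed tube; concentrate in vacuo; then Me3NO (anhydrous), THF, 65 °C; then 10% aq. citric acid, 0 °C to rt
Reagents that add atoms: trimethylamine N-oxide, C[N+](C)(C)[O-]
Why: Thermal, concerted but asynchronous [4+2] cycloaddition of the electron-rich diene C5=C4(OSi)–C3a=C7a(OSi)(O1) with the vinylboronate, in which the nucleophilic terminus C5 bonds to the β-carbon C6 and the boron-bearing carbon C7 to the acetal-type terminus C7a; the closest precedents are Diels–Alder reactions of 1,3-bis(silyloxy)-1-alkoxydienes and of vinylboronic esters. The only ring closed is the carbocycle C3a–C4–C5–C6–C7–C7a, formed by intermolecular [4+2] annulation onto the existing dihydrofuran. C7 is the only lasting new stereocenter: endo boron (over O1 and C7a) on the diene face anti to the bulky C(CH3)(OSiMe3)R group at C2 gives (7R), the syn-face endo approach that would give (7S) clashes with that group, and C7a becomes planar again. Regioselectivity is secured by the push of three oxygen substituents toward C5, and chemoselectivity by the far higher reactivity of the silyl ketene acetal diene compared with the isolated and carboxyl-conjugated alkenes. Me3NO then oxidises the C–B bond with retention under anhydrous conditions, so that no α-boryl carbonyl compound is formed. Mild acid finally expels silanol from C7a while O1 stays bound, which restores the C3a=C7a double bond of the vinylogous ester and frees both hydroxyl groups and the acid.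

Compound list
1 | (2S)-5-oxotetrahydrofuran-2-carboxylic acid | OC(=O)[C@@H]1CCC(=O)O1 | starting material
2 | Meldrum's acid (2,2-dimethyl-1,3-dioxane-4,6-dione) | CC1(C)OC(=O)CC(=O)O1 | starting material
3 | 5-{hydroxy[(2S)-5-oxotetrahydrofuran-2-yl]methylidene}-2,2-dimethyl-1,3-dioxane-4,6-dione (acyl Meldrum's acid) | CC1(C)OC(=O)C(=C(O)[C@@H]2CCC(=O)O2)C(=O)O1 | intermediate
4 | allyl 3-oxo-3-[(2S)-5-oxotetrahydrofuran-2-yl]propanoate | C=CCOC(=O)CC(=O)[C@@H]1CCC(=O)O1 | intermediate
5 | geranyl bromide [(2E)-1-bromo-3,7-dimethylocta-2,6-diene] | CC(C)=CCC/C(C)=C/CBr | starting material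
6 | allyl (4E)-5,9-dimethyl-2-[(2S)-5-oxotetrahydrofuran-2-carbonyl]deca-4,8-dienoate (both C2 epimers) | C=CCOC(=O)C(C/C=C(\C)CCC=C(C)C)C(=O)[C@@H]1CCC(=O)O1 | intermediate
7 | (5S)-5-[(4E)-5,9-dimethyldeca-4,8-dienoyl]dihydrofuran-2(3H)-one | CC(C)=CCC/C(C)=C/CCC(=O)[C@@H]1CCC(=O)O1 | intermediate
8 | (5S)-5-[(2S,5E)-2-hydroxy-6,10-dimethylundeca-5,9-dien-2-yl]dihydrofuran-2(3H)-one | C/C(=C\CC[C@](C)(O)[C@@H]1CCC(=O)O1)CCC=C(C)C | intermediate
9 | (5S)-5-[(2S,5E,9E)-2,11-dihydroxy-6,10-dimethylundeca-5,9-dien-2-yl]dihydrofuran-2(3H)-one | C/C(=C\CC[C@](C)(O)[C@@H]1CCC(=O)O1)CC/C=C(\C)CO | intermediate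
10 | (2E,6E,10S)-10-hydroxy-2,6,10-trimethyl-10-[(2S)-5-oxotetrahydrofuran-2-yl]deca-2,6-dienal | C/C(=C\CC[C@](C)(O)[C@@H]1CCC(=O)O1)CC/C=C(\C)C=O | intermediate
11 | (2E,6E,10S)-10-hydroxy-2,6,10-trimethyl-10-[(2S)-5-oxotetrahydrofuran-2-yl]deca-2,6-dienoic acid | C/C(=C\CC[C@](C)(O)[C@@H]1CCC(=O)O1)CC/C=C(\C)C(=O)O | intermediate
12 | (2E,6E,10S)-10-[(2S,4RS)-4-acetyl-5-oxotetrahydrofuran-2-yl]-10-hydroxy-2,6,10-trimethyldeca-2,6-dienoic acid | C/C(=C\CC[C@](C)(O)[C@@H]1CC(C(C)=O)C(=O)O1)CC/C=C(\C)C(=O)O | intermediate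
13 | trimethylsilyl (2E,6E,10S)-2,6,10-trimethyl-10-(trimethylsilyloxy)-10-[(2S)-5-(trimethylsilyloxy)-4-[1-(trimethylsilyloxy)ethenyl]-2,3-dihydrofuran-2-yl]deca-2,6-dienoate | C/C(=C\CC[C@](C)(O[Si](C)(C)C)[C@@H]1CC(C(=C)O[Si](C)(C)C)=C(O[Si](C)(C)C)O1)CC/C=C(\C)C(=O)O[Si](C)(C)C | intermediate
14 | vinylboronic acid pinacol ester (4,4,5,5-tetramethyl-2-vinyl-1,3,2-dioxaborolane) | C=CB1OC(C)(C)C(C)(C)O1 | starting material
15 | trimethylsilyl (2E,6E,10S)-2,6,10-trimethyl-10-(trimethylsilyloxy)-10-[(2S,7R,7aS)-7-(4,4,5,5-tetramethyl-1,3,2-dioxaborolan-2-yl)-4,7a-bis(trimethylsilyloxy)-2,3,5,6,7,7a-hexahydro-1-benzofuran-2-yl]deca-2,6-dienoate (boronate cycloadduct) | C/C(=C\CC[C@](C)(O[Si](C)(C)C)[C@@H]1CC2=C(O[Si](C)(C)C)CC[C@@H](B3OC(C)(C)C(C)(C)O3)[C@@]2(O[Si](C)(C)C)O1)CC/C=C(\C)C(=O)O[Si](C)(C)C | intermediate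
16 | trimethylsilyl (2E,6E,10S)-2,6,10-trimethyl-10-(trimethylsilyloxy)-10-[(2S,7R,7aR)-7-[(4,4,5,5-tetramethyl-1,3,2-dioxaborolan-2-yl)oxy]-4,7a-bis(trimethylsilyloxy)-2,3,5,6,7,7a-hexahydro-1-benzofuran-2-yl]deca-2,6-dienoate (borate ester) | C/C(=C\CC[C@](C)(O[Si](C)(C)C)[C@@H]1CC2=C(O[Si](C)(C)C)CC[C@@H](OB3OC(C)(C)C(C)(C)O3)[C@@]2(O[Si](C)(C)C)O1)CC/C=C(\C)C(=O)O[Si](C)(C)C | intermediate
17 | (2E,6E,10S)-10-hydroxy-10-[(2S,7R)-7-hydroxy-4-oxo-2,3,4,5,6,7-hexahydro-1-benzofuran-2-yl]-2,6,10-trimethyldeca-2,6-dienoic acid | C/C(=C\CC[C@](C)(O)[C@@H]1CC2=C(O1)[C@H](O)CCC2=O)CC/C=C(\C)C(=O)O | target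

Total step count: 9 steps. Longest linear sequence: 9 steps (1 to 17).

Steps most likely to fail

1. Step 9. The cycloaddition may show poor endo and π-facial discrimination, because C2 is remote from the reacting termini, so that both configurations arise at C7. A slow reaction at the doubly oxygenated terminus C7a, or loss of boron together with the silyloxy group from C7a, are secondary concerns. Fallback: the configuration at C7 is set by reagent control instead of by the cycloaddition. It sets out from 17 (as the C7-epimeric mixture delivered by step 9) and comes back at 17. MnO2 in CH2Cl2 at rt should oxidise the allylic C7 carbinol of both epimers to the ene-dione (2E,6E,10S)-10-[(2S)-4,7-dioxo-2,3,4,5,6,7-hexahydro-1-benzofuran-2-yl]-10-hydroxy-2,6,10-trimethyldeca-2,6-dienoic acid F1. Corey–Bakshi–Shibata reduction ((S)-2-methyl-CBS-oxazaborolidine, catecholborane, toluene, −78 °C) should then reduce the C7 ketone, which is more electrophilic than the vinylogous ester carbonyl C4, to the (7R) alcohol 17; the unsaturated C7a side acts as the large substituent. F1 has to be kept cold and neutral because it can tautomerise to the hydroquinone.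

2. Step 4. The methyl addition may show poor diastereofacial selectivity if the lactone oxygen takes part in chelation or the Felkin–Anh preference is weak. Fallback: both C2 and C1' are set by a Sharpless asymmetric epoxidation and a stereospecific epoxide opening. This fallback does not start from a compound of the main route; it sets out from commercial (2Z,6E)-farnesol F2 and comes back at 8.
 - Epoxidation (Ti(O-i-Pr)4, D-(−)-diethyl tartrate, t-BuOOH, 4 Å molecular sieves, CH2Cl2, −20 °C) should give [(2R,3S)-3-[(3E)-4,8-dimethylnona-3,7-dien-1-yl]-3-methyloxiran-2-yl]methanol F3.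
 - Appel-type iodination (I2, PPh3, imidazole, Et2O–MeCN, 0 °C) should give (2S,3S)-3-[(3E)-4,8-dimethylnona-3,7-dien-1-yl]-2-(iodomethyl)-3-methyloxirane F4.
 - Alkylation of LiCH2CO2t-Bu (from tert-butyl acetate and LiN(i-Pr)2, THF–DMPU, −78 to −20 °C) should give tert-butyl 3-[(2R,3S)-3-[(3E)-4,8-dimethylnona-3,7-dien-1-yl]-3-methyloxiran-2-yl]propanoate F5.
 - Camphorsulfonic acid (cat.) in CH2Cl2 should induce 5-exo opening of the epoxide by the ester carbonyl oxygen with inversion at C2 and loss of isobutene, giving 8.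

3. Step 5. The allylic oxidation may be incomplete or attack the allylic positions of the internal trisubstituted alkene. Fallback: the oxidised terminus is introduced by alkene metathesis instead of C–H oxidation. It sets out from 8 and comes back at 11. Cross-metathesis of the terminal isopropylidene group of 8 with methacrolein (second-generation Hoveyda–Grubbs catalyst, CH2Cl2, 40 °C) should give the (E)-enal 10 directly with loss of isobutene, and the Pinnick half of step 6 then gives 11. This fallback forms no compound outside the compound list (F0).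

Further compounds
F1 | step 9 | (2E,6E,10S)-10-[(2S)-4,7-dioxo-2,3,4,5,6,7-hexahydro-1-benzofuran-2-yl]-10-hydroxy-2,6,10-trimethyldeca-2,6-dienoic acid | C/C(=C\CC[C@](C)(O)[C@@H]1CC2=C(O1)C(=O)CCC2=O)CC/C=C(\C)C(=O)O
F2 | step 4 | (2Z,6E)-farnesol [(2Z,6E)-3,7,11-trimethyldodeca-2,6,10-trien-1-ol] | CC(C)=CCC/C(C)=C/CC/C(C)=C\CO
F3 | step 4 | [(2R,3S)-3-[(3E)-4,8-dimethylnona-3,7-dien-1-yl]-3-methyloxiran-2-yl]methanol | OC[C@H]1O[C@@]1(C)CC/C=C(\C)CCC=C(C)C
F4 | step 4 | (2S,3S)-3-[(3E)-4,8-dimethylnona-3,7-dien-1-yl]-2-(iodomethyl)-3-methyloxirane | IC[C@H]1O[C@@]1(C)CC/C=C(\C)CCC=C(C)C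
F5 | step 4 | tert-butyl 3-[(2R,3S)-3-[(3E)-4,8-dimethylnona-3,7-dien-1-yl]-3-methyloxiran-2-yl]propanoate | CC(C)(C)OC(=O)CC[C@H]1O[C@@]1(C)CC/C=C(\C)CCC=C(C)C
F0 | step 5 | none | none
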